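A one-sided end group reacts once with a first end group and makes a capped end. Second end groups join first end groups to make links, links turn into the isomer of the product, and second end groups also condense with each other. We compare links with capped ends in four flasks.

| flask | first end groups | second end groups | one-sided end groups | remark | time |
|---|---|---|---|---|---|
| Friday's | 10 mM | 0.98 equiv | 1 mM | run made earlier |  |
| Monday's | 10 mM | 0.49 equiv | 1 mM | run made earlier |  |
| Sunday's | 10 mM | 2 equiv | 1 mM | run made earlier |  |
| west | 10 mM (fed, over 15 d) | 0.980 equiv | 1.00 mM | all else is in the flask from the start; the feed brings no volume worth counting | 25 d |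
| north-east | 10 mM | 0.980 equiv (in portions, 2, over 15 d) | 1.00 mM | first portion at the start, last at 15 d | 25 d |
| north-west | 10 mM | 0.980 equiv | 1.00 mM | everything together at the start | 25 d |
| south-east | 10 mM | 0.980 equiv (fed, over 15 d) | 1.00 mM | all else is in the flask from the start; the feed brings no volume worth counting | 25 d |

| run | time / d | links / % | capped ends / % |
|---|---|---|---|
| Friday's | 4.00 | 12 | 7 |
| Friday's | 8.00 | 4 | 7 |
| Friday's | 12.0 | 6 | 9 |
| Friday's | 15.0 | 5 | 10 |
| Monday's | 4.00 | 11 | 9 |
| Monday's | 8.00 | 4 | 11 |
| Monday's | 12.0 | 5 | 12 |
| Monday's | 15.0 | 2 | 12 |
| Sunday's | 2.08 | 27 | 7 |
| Sunday's | 5.00 | 10 | 8 |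
| Sunday's | 10.0 | 5 | 9 |
| Sunday's | 15.0 | 4 | 8 |

(each reading ± 2 percentage points)

- what was read earlier has a scatter of 2 percentage points, one standard deviation
- steps under discussion: 2 second end groups -> self-condensation product; first end groups + second end groups <-> links; links <-> isomer of the product; first end groups + one-sided end groups -> capped ends

1. the flask with the highest share of links in links plus capped ends ("all alike" if they lie within 1.5 percentage points) (west / north-east / north-west / south-east / all alike)
2. share of links in links plus capped ends at the end, west
3. share of links in links plus capped ends at the end, north-east
4. share of links in links plus capped ends at the end, north-west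
5. share of links in links plus capped ends at the end, south-east

One-sided end groups are the limiting reagent of capping. So capped ends, as a fraction of the first end groups charged, stop at the ratio of the two charges, 10.0%. We call this the capping ceiling. West, north-east, north-west and south-east each take 1.00 mM of one-sided end groups on 10 mM of first end groups, so they share this ceiling.

Friday's run, charged like north-west, reads capped ends of 9% after 12.0 d and 10% after 15.0 d, with a scatter of 2 percentage points. We therefore take capping as finished by 25 d. The share is then links divided by links plus the ceiling, and we still have to estimate the smaller term, links.

If links stood at 25 d where Friday's last reading has them, 5% after 15.0 d, our reckoning for north-west would be 33.3%. But the reading is coarse. The neighbouring readings, 4% and 6%, give 28.6% and 37.5%. A small error in links becomes a large one in the share.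

The forecast gives 36% for west, 39% for north-east, 34% for north-west and 36% for south-east. It picks north-east, saying “The late second portion in north-east leaves the most fresh linking”. Its north-west figure stands 0.70 points above ours.

The flasks give 17.6% in west, 37.8% in north-east, 26.2% in north-west and 35.5% in south-east, so north-east stands highest.

    2 second end groups → self-condensation product (k = 2.56 L mol⁻¹ h⁻¹)
    first end groups + second end groups ⇌ links (K = 88.0 L mol⁻¹, k = 4.90 L mol⁻¹ h⁻¹)
    links ⇌ isomer of the product (K = 1.50, k = 0.00352 h⁻¹)
    first end groups + one-sided end groups → capped ends (k = 10.7 L mol⁻¹ h⁻¹)

West is where forecast and flask part widest among the printed figures, by 18 points. At 25.0 d, west holds capped ends at 10.0%, one-sided end groups at 0% of their charge, and links at 2.14%, and the ceiling turns those links into 17.6%. A flask like west with 4.0 mM of one-sided end groups has a ceiling of 40.0%. It holds capped ends at 40.0% and links at 1.42%, and its share is 3.42%.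

All runs stem from a simulated flask for substances that don't exist.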